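**Retrosynthetic overview**

1. The cyclohexene carbons are called C1'' (C–CH3), C2'' (=CH), C3'' (CH on flavone C8), C4'' (CH bearing the aroyl group), C5'' (CH bearing the dihydroxyphenyl ring) and C6'' (CH2). The last step uses fluoride to remove six silyl ethers and, by SE2' loss of a boryl group from C2'', to move the ring alkene from C1''=C6'' to C1''=C2''.
2. Key disconnection: C2''–C3'' and C4''–C5'' are made together in an enantioselective exo Diels–Alder reaction. The dienophile is an (E)-enone whose β-carbon carries flavone C8 (C3''=C4''); the diene is a (1E,3E)-1-boryl-2-methyl-4-arylbutadiene (C2''–C1''–C6''–C5'').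
3. Enabling feature: the hydroxyl on C2 of the 2,4-dihydroxy-3-prenylbenzoyl ring is ortho to the ketone on C4''. This O–H/C=O pair chelates a chiral borate, which activates the enone and covers one face. In addition, C2'' is the allylic neighbour of the alkene that the cycloaddition leaves behind, so a boron placed there delivers the alkene to its true position.
4. The enone comes from aldol condensation of the flavone-8-carbaldehyde (from the 8-iodide by formylation) with silylated 2,4-dihydroxy-3-prenylacetophenone. The diene comes from 2,4-dihydroxybenzaldehyde by Wittig and boron–Wittig olefination.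
5. Ring order: the benzene rings are bought; pyranone ring C of the flavone is closed first (enolate acylation, cyclodehydration); the cyclohexene is closed in the last step but one.

Key step: step 15

Notation: TBS = tert-butyldimethylsilyl, TBSO = tert-butyldimethylsilyloxy, prenyl = 3-methylbut-2-en-1-yl, Bpin = 4,4,5,5-tetramethyl-1,3,2-dioxaborolan-2-yl.

Assumption: VANOL shields one face of this enone, by analogy with other 2'-hydroxychalcones; whichever antipode delivers the drawn enantiomer of 22 in a trial is used.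

**Route**

Step 1
Reactants: 1 2,4,6-trihydroxyacetophenone
Product: 2 1-[2-hydroxy-4,6-bis(TBSO)phenyl]ethanone
Conditions: TBSCl (2.1 equiv), imidazole, DMF, 0 °C → rt
Reagents that add atoms: tert-butyldimethylsilyl chloride, CC(C)(C)[Si](C)(C)Cl
Why: Phenol O-silylation in which the para hydroxyl and one of the two equivalent ortho hydroxyls react, while the remaining ortho hydroxyl is held in a hydrogen bond to the acetyl C=O and should stay free.

Step 2
Reactants: 2 1-[2-hydroxy-4,6-bis(TBSO)phenyl]ethanone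
Product: 3 1-[2-hydroxy-3-iodo-4,6-bis(TBSO)phenyl]ethanone
Conditions: N-iodosuccinimide (1.0 equiv), CH2Cl2, 0 °C, dark
Reagents that add atoms: N-iodosuccinimide, O=C1CCC(=O)N1I
Why: Electrophilic aromatic iodination ortho to the free phenol, the only other open position lying between two bulky silyloxy groups; the halogen goes in before any alkene is present.

Step 3
Reactants: 3 1-[2-hydroxy-3-iodo-4,6-bis(TBSO)phenyl]ethanone
Product: 4 1-[2-hydroxy-3-iodo-4,6-bis(TBSO)phenyl]-5-methylhex-4-en-1-one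
Conditions: LiN(iPr)2 (2.2 equiv), THF, −78 °C; prenyl bromide (1.05 equiv), −78 → −30 °C; aq NH4Cl
Reagents that add atoms: prenyl bromide, CC(C)=CCBr
Why: C-Alkylation of the phenolate–enolate dianion by SN2 displacement on the primary allylic bromide, which brings in the chain that becomes the 3-prenyl group of the flavone; amide bases do not exchange the aryl iodide.

Step 4
Reactants: 5 methyl 2,4-dihydroxybenzoate
Product: 6 methyl 2-hydroxy-4-(prenyloxy)benzoate
Conditions: prenyl bromide (1.1 equiv), K2CO3, acetone, reflux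
Reagents that add atoms: prenyl bromide, CC(C)=CCBr
Why: Williamson ether synthesis at the more acidic para hydroxyl; the ortho hydroxyl is hydrogen-bonded to the ester and should not react.

Step 5
Reactants: 6 methyl 2-hydroxy-4-(prenyloxy)benzoate
Product: 7 2-hydroxy-4-(prenyloxy)benzoic acid
Conditions: NaOH (2 M aq), MeOH, 60 °C; then 1 M HCl to pH 3, 0 °C
Reagents that add atoms: sodium hydroxide, [Na+].[OH-]
Why: Saponification of the methyl ester; the aryl prenyl ether is stable to base and the acidification is kept cold and dilute.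

Step 6
Reactants: 7 2-hydroxy-4-(prenyloxy)benzoic acid
Product: 9 2-(TBSO)-4-(prenyloxy)benzoyl chloride, via bis-silylated acid 8 (not isolated)
Conditions: TBSCl (2.3 equiv), imidazole, DMF, rt; solvent change; (COCl)2 (1.2 equiv), DMF (cat.), CH2Cl2, 0 °C → rt
Reagents that add atoms: tert-butyldimethylsilyl chloride, CC(C)(C)[Si](C)(C)Cl; oxalyl chloride, O=C(Cl)C(Cl)=O
Why: Silylation of phenol and acid, then conversion of the silyl ester into the acid chloride by Vilsmeier-type activation, which forms no HCl and so spares the prenyl ether.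

Step 7
Reactants: 4 1-[2-hydroxy-3-iodo-4,6-bis(TBSO)phenyl]-5-methylhex-4-en-1-one; 9 2-(TBSO)-4-(prenyloxy)benzoyl chloride
Product: 11 8-iodo-3-prenyl-2-[2-(TBSO)-4-(prenyloxy)phenyl]-5,7-bis(TBSO)-4H-chromen-4-one, via 1,3-diketone 10 (not isolated)
Conditions: LiN(SiMe3)2 (3.2 equiv), THF, −78 °C; 9 (1.05 equiv), −78 → 0 °C; aq NH4Cl; then AcOH, 80 °C
Reagents that add atoms: none
Why: Claisen-type C-acylation of the ketone enolate (the diketone of a Baker–Venkataraman flavone synthesis) followed by cyclodehydration, in which the only free phenol adds to the new aryl ketone and water is lost, closing pyranone ring C with iodine at C8.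

Step 8
Reactants: 11 8-iodo-3-prenyl-2-[2-(TBSO)-4-(prenyloxy)phenyl]-5,7-bis(TBSO)-4H-chromen-4-one
Product: 12 4-oxo-3-prenyl-2-[2-(TBSO)-4-(prenyloxy)phenyl]-5,7-bis(TBSO)-4H-chromene-8-carbaldehyde
Conditions: Pd(PPh3)4 (5 mol %), CO (3 atm), Bu3SnH (1.1 equiv, syringe pump), toluene, 50 °C
Reagents that add atoms: carbon monoxide, [C-]#[O+]
Why: Palladium-catalysed reductive carbonylation of the aryl iodide (oxidative addition, CO insertion, hydride transfer from tin), a neutral formylation that should tolerate the silyl ethers, the chromone and the trisubstituted alkenes.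

Step 9
Reactants: 13 2,4-dihydroxyacetophenone
Product: 14 1-(2,4-dihydroxy-3-prenylphenyl)ethanone
Conditions: prenyl bromide (1.0 equiv), KOH (10% aq), 0 °C → rt
Reagents that add atoms: prenyl bromide, CC(C)=CCBr
Why: C-Prenylation of the resorcinol dianion in water, a known reaction of this ketone that takes place mainly at C3 between the two oxygens; O-alkylated and C5-alkylated by-products are removed by chromatography.

Step 10
Reactants: 14 1-(2,4-dihydroxy-3-prenylphenyl)ethanone
Product: 15 1-[2-hydroxy-3-prenyl-4-(TBSO)phenyl]ethanone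
Conditions: TBSCl (1.05 equiv), imidazole, CH2Cl2, 0 °C
Reagents that add atoms: tert-butyldimethylsilyl chloride, CC(C)(C)[Si](C)(C)Cl
Why: Selective O-silylation of the para hydroxyl; the ortho hydroxyl is chelated to the ketone and stays free, as needed for boron chelation in step 15.

Step 11
Reactants: 15 1-[2-hydroxy-3-prenyl-4-(TBSO)phenyl]ethanone; 12 4-oxo-3-prenyl-2-[2-(TBSO)-4-(prenyloxy)phenyl]-5,7-bis(TBSO)-4H-chromene-8-carbaldehyde
Product: 17 8-{(1E)-3-[2-hydroxy-3-prenyl-4-(TBSO)phenyl]-3-oxoprop-1-en-1-yl}-3-prenyl-2-[2-(TBSO)-4-(prenyloxy)phenyl]-5,7-bis(TBSO)-4H-chromen-4-one, via aldol adduct 16 (not isolated)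
Conditions: LiN(SiMe3)2 (2.2 equiv), THF, −78 °C; 12, −78 → −20 °C; AcOH; then pyridinium p-toluenesulfonate (0.2 equiv), toluene, 60 °C
Reagents that add atoms: none
Why: Directed aldol addition of the ketone dianion to the non-enolisable aldehyde, then acid-catalysed dehydration (a Claisen–Schmidt condensation in two stages), which should give the E enone because the carbinol next to electron-rich ring A ionises easily and the trans alkene is the stable one.

Step 12
Reactants: 18 2,4-dihydroxybenzaldehyde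
Product: 19 2,4-bis(TBSO)benzaldehyde
Conditions: TBSCl (2.3 equiv), imidazole, DMF, rt
Reagents that add atoms: tert-butyldimethylsilyl chloride, CC(C)(C)[Si](C)(C)Cl
Why: Exhaustive phenol O-silylation, which keeps the aryl ring electron-rich for the later cycloaddition.

Step 13
Reactants: 19 2,4-bis(TBSO)benzaldehyde
Product: 20 (3E)-4-[2,4-bis(TBSO)phenyl]but-3-en-2-one
Conditions: Ph3P=CHC(O)CH3 (1.3 equiv), toluene, 90 °C
Reagents that add atoms: 1-(triphenylphosphoranylidene)propan-2-one, CC(=O)C=P(c1ccccc1)(c1ccccc1)c1ccccc1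
Why: Wittig olefination with a stabilised ylide under neutral conditions, which is E-selective and leaves the aryl silyl ethers untouched.

Step 14
Reactants: 20 (3E)-4-[2,4-bis(TBSO)phenyl]but-3-en-2-one
Product: 21 2-{(1E,3E)-4-[2,4-bis(TBSO)phenyl]-2-methylbuta-1,3-dien-1-yl}-4,4,5,5-tetramethyl-1,3,2-dioxaborolane
Conditions: CH2(Bpin)2 (1.3 equiv), lithium 2,2,6,6-tetramethylpiperidide (1.3 equiv), THF, 0 °C; then 20, −78 °C → rt; aq NH4Cl
Reagents that add atoms: bis(4,4,5,5-tetramethyl-1,3,2-dioxaborolan-2-yl)methane, CC1(C)OB(CB2OC(C)(C)C(C)(C)O2)OC1(C)C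
Why: Boron–Wittig olefination (1,2-addition of the lithiated gem-diboryl methane to the ketone, then syn elimination of the boron–oxygen unit), expected to place boron trans to the larger styryl group and so give the (1E,3E)-dienylboronate.

Step 15
Reactants: 17 8-{(1E)-3-[2-hydroxy-3-prenyl-4-(TBSO)phenyl]-3-oxoprop-1-en-1-yl}-3-prenyl-2-[2-(TBSO)-4-(prenyloxy)phenyl]-5,7-bis(TBSO)-4H-chromen-4-one; 21 2-{(1E,3E)-4-[2,4-bis(TBSO)phenyl]-2-methylbuta-1,3-dien-1-yl}-4,4,5,5-tetramethyl-1,3,2-dioxaborolane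
Product: 22 8-[(1S,2R,5R,6R)-2-Bpin-5-[2,4-bis(TBSO)phenyl]-6-[2-hydroxy-3-prenyl-4-(TBSO)benzoyl]-3-methylcyclohex-3-en-1-yl]-3-prenyl-2-[2-(TBSO)-4-(prenyloxy)phenyl]-5,7-bis(TBSO)-4H-chromen-4-one (exo adduct)
Conditions: B(OPh)3 (0.3 equiv), VANOL (0.3 equiv, the one antipode that delivers 22), 5 Å MS, PhCF3, 40 °C, 21 (1.5 equiv)
Reagents that add atoms: none
Why: The boron of the catalyst binds the phenolate oxygen and the ketone oxygen of 17 in a six-membered chelate, which lowers the enone LUMO so that the electron-rich diene 21 adds in a normal-demand, concerted but asynchronous (4+2) cycloaddition with C2''–C3'' bonding ahead of C4''–C5'' bonding; the closest known reaction type is the chiral borate-catalysed Diels–Alder reaction of 2'-hydroxychalcones with 1-aryl-3-methylbutadienes, combined with the known use of 1-boryl dienes that leave an allylboronate in the adduct. The cyclohexene ring is closed intermolecularly, both new bonds forming suprafacially on one face of each partner. C3'' and C4'' should come out trans because the E geometry of the enone is conserved, C5'' is fixed by the exo orientation (aroyl group away from the diene, flavonyl group under it), which puts its aryl group trans to the aroyl group and cis to the flavonyl group, the absolute sense is set by the VANOL borate covering one face of the chelated enone, and the configuration at the boron-bearing C2'' follows from the E boryl alkene and is erased in step 16. Regioselectivity is needed and is secured by the diene, whose 4-aryl and 2-methyl groups both make the boron-bearing terminus the nucleophilic end that meets the electrophilic β-carbon C3''. Exo selectivity is needed and rests on two features of the substrates: in the endo approach the flavonyl group on C3'' and the pinacolboryl group on C2'', the two largest groups, would be nearly eclipsed across the forming bond, whereas in the exo approach the flat chelated aroyl unit lies below the flat silyloxyaryl ring of the diene. Without the ortho hydroxyl of the aroyl ring neither this activation nor the face control would be available.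

Step 16
Reactants: 22 exo adduct (allylic pinacol boronate with six silyl ethers)
Product: 23 8-[(1S,5R,6S)-6-(2,4-dihydroxy-3-prenylbenzoyl)-5-(2,4-dihydroxyphenyl)-3-methylcyclohex-2-en-1-yl]-5,7-dihydroxy-2-[2-hydroxy-4-(prenyloxy)phenyl]-3-prenyl-4H-chromen-4-one (CNP0082413.1)
Conditions: Bu4NF·3H2O (12 equiv), THF (degassed), 0 → 40 °C; aq NH4Cl
Reagents that add atoms: none
Why: Fluoride forms the boronate complex of the allylic pinacol boronate, which water protonates at the γ-carbon C6'' (SE2' protodeboronation with allylic transposition), so the alkene moves to C1''=C2'' while the same reagent cleaves all six aryl silyl ethers; no stereocentre is created, and C4'', trans to both neighbours, is already the thermodynamic epimer and should not change under the basic conditions.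

**Compound list**

1 | 2,4,6-trihydroxyacetophenone | CC(=O)c1c(O)cc(O)cc1O | starting material
2 | 1-[2-hydroxy-4,6-bis(TBSO)phenyl]ethanone | CC(=O)c1c(O)cc(O[Si](C)(C)C(C)(C)C)cc1O[Si](C)(C)C(C)(C)C | intermediate
3 | 1-[2-hydroxy-3-iodo-4,6-bis(TBSO)phenyl]ethanone | CC(=O)c1c(O)c(I)c(O[Si](C)(C)C(C)(C)C)cc1O[Si](C)(C)C(C)(C)C | intermediate
4 | 1-[2-hydroxy-3-iodo-4,6-bis(TBSO)phenyl]-5-methylhex-4-en-1-one | CC(C)=CCCC(=O)c1c(O)c(I)c(O[Si](C)(C)C(C)(C)C)cc1O[Si](C)(C)C(C)(C)C | intermediate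
5 | methyl 2,4-dihydroxybenzoate | COC(=O)c1ccc(O)cc1O | starting material
6 | methyl 2-hydroxy-4-(prenyloxy)benzoate | COC(=O)c1ccc(OCC=C(C)C)cc1O | intermediate
7 | 2-hydroxy-4-(prenyloxy)benzoic acid | OC(=O)c1ccc(OCC=C(C)C)cc1O | intermediate
8 | tert-butyldimethylsilyl 2-(TBSO)-4-(prenyloxy)benzoate | CC(C)=CCOc1ccc(C(=O)O[Si](C)(C)C(C)(C)C)c(O[Si](C)(C)C(C)(C)C)c1 | intermediate
9 | 2-(TBSO)-4-(prenyloxy)benzoyl chloride | CC(C)=CCOc1ccc(C(Cl)=O)c(O[Si](C)(C)C(C)(C)C)c1 | intermediate
10 | 1-[2-hydroxy-3-iodo-4,6-bis(TBSO)phenyl]-2-prenyl-3-[2-(TBSO)-4-(prenyloxy)phenyl]propane-1,3-dione | CC(C)=CCC(C(=O)c1ccc(OCC=C(C)C)cc1O[Si](C)(C)C(C)(C)C)C(=O)c1c(O)c(I)c(O[Si](C)(C)C(C)(C)C)cc1O[Si](C)(C)C(C)(C)C | intermediate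
11 | 8-iodo-3-prenyl-2-[2-(TBSO)-4-(prenyloxy)phenyl]-5,7-bis(TBSO)-4H-chromen-4-one | O=c1c(CC=C(C)C)c(-c2ccc(OCC=C(C)C)cc2O[Si](C)(C)C(C)(C)C)oc2c(I)c(O[Si](C)(C)C(C)(C)C)cc(O[Si](C)(C)C(C)(C)C)c12 | intermediate
12 | 4-oxo-3-prenyl-2-[2-(TBSO)-4-(prenyloxy)phenyl]-5,7-bis(TBSO)-4H-chromene-8-carbaldehyde | O=Cc1c(O[Si](C)(C)C(C)(C)C)cc(O[Si](C)(C)C(C)(C)C)c2c(=O)c(CC=C(C)C)c(-c3ccc(OCC=C(C)C)cc3O[Si](C)(C)C(C)(C)C)oc12 | intermediate
13 | 2,4-dihydroxyacetophenone | CC(=O)c1ccc(O)cc1O | starting material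
14 | 1-(2,4-dihydroxy-3-prenylphenyl)ethanone | CC(=O)c1ccc(O)c(CC=C(C)C)c1O | intermediate
15 | 1-[2-hydroxy-3-prenyl-4-(TBSO)phenyl]ethanone | CC(=O)c1ccc(O[Si](C)(C)C(C)(C)C)c(CC=C(C)C)c1O | intermediate
16 | 8-{1-hydroxy-3-[2-hydroxy-3-prenyl-4-(TBSO)phenyl]-3-oxopropyl}-3-prenyl-2-[2-(TBSO)-4-(prenyloxy)phenyl]-5,7-bis(TBSO)-4H-chromen-4-one (racemic carbinol) | CC(C)=CCc1c(O[Si](C)(C)C(C)(C)C)ccc(C(=O)CC(O)c2c(O[Si](C)(C)C(C)(C)C)cc(O[Si](C)(C)C(C)(C)C)c3c(=O)c(CC=C(C)C)c(-c4ccc(OCC=C(C)C)cc4O[Si](C)(C)C(C)(C)C)oc23)c1O | intermediate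
17 | 8-{(1E)-3-[2-hydroxy-3-prenyl-4-(TBSO)phenyl]-3-oxoprop-1-en-1-yl}-3-prenyl-2-[2-(TBSO)-4-(prenyloxy)phenyl]-5,7-bis(TBSO)-4H-chromen-4-one | CC(C)=CCc1c(O[Si](C)(C)C(C)(C)C)ccc(C(=O)/C=C/c2c(O[Si](C)(C)C(C)(C)C)cc(O[Si](C)(C)C(C)(C)C)c3c(=O)c(CC=C(C)C)c(-c4ccc(OCC=C(C)C)cc4O[Si](C)(C)C(C)(C)C)oc23)c1O | intermediate
18 | 2,4-dihydroxybenzaldehyde | O=Cc1ccc(O)cc1O | starting material
19 | 2,4-bis(TBSO)benzaldehyde | O=Cc1ccc(O[Si](C)(C)C(C)(C)C)cc1O[Si](C)(C)C(C)(C)C | intermediate
20 | (3E)-4-[2,4-bis(TBSO)phenyl]but-3-en-2-one | CC(=O)/C=C/c1ccc(O[Si](C)(C)C(C)(C)C)cc1O[Si](C)(C)C(C)(C)C | intermediate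
21 | 2-{(1E,3E)-4-[2,4-bis(TBSO)phenyl]-2-methylbuta-1,3-dien-1-yl}-4,4,5,5-tetramethyl-1,3,2-dioxaborolane | CC(/C=C/c1ccc(O[Si](C)(C)C(C)(C)C)cc1O[Si](C)(C)C(C)(C)C)=C\B1OC(C)(C)C(C)(C)O1 | intermediate
22 | 8-[(1S,2R,5R,6R)-2-Bpin-5-[2,4-bis(TBSO)phenyl]-6-[2-hydroxy-3-prenyl-4-(TBSO)benzoyl]-3-methylcyclohex-3-en-1-yl]-3-prenyl-2-[2-(TBSO)-4-(prenyloxy)phenyl]-5,7-bis(TBSO)-4H-chromen-4-one | CC(C)=CCOc1ccc(-c2oc3c([C@H]4[C@@H](B5OC(C)(C)C(C)(C)O5)C(C)=C[C@@H](c5ccc(O[Si](C)(C)C(C)(C)C)cc5O[Si](C)(C)C(C)(C)C)[C@@H]4C(=O)c4ccc(O[Si](C)(C)C(C)(C)C)c(CC=C(C)C)c4O)c(O[Si](C)(C)C(C)(C)C)cc(O[Si](C)(C)C(C)(C)C)c3c(=O)c2CC=C(C)C)c(O[Si](C)(C)C(C)(C)C)c1 | intermediate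
23 | 8-[(1S,5R,6S)-6-(2,4-dihydroxy-3-prenylbenzoyl)-5-(2,4-dihydroxyphenyl)-3-methylcyclohex-2-en-1-yl]-5,7-dihydroxy-2-[2-hydroxy-4-(prenyloxy)phenyl]-3-prenyl-4H-chromen-4-one (CNP0082413.1) | CC(C)=CCOc1ccc(-c2oc3c([C@H]4C=C(C)C[C@@H](c5ccc(O)cc5O)[C@@H]4C(=O)c4ccc(O)c(CC=C(C)C)c4O)c(O)cc(O)c3c(=O)c2CC=C(C)C)c(O)c1 | target

**Step count and risks**

Total step count: 16. Longest linear sequence: 8 steps (1, 2, 3, 7, 8, 11, 15, 16).

Steps most likely to fail:

Step 15. The cycloaddition may be slow at the β-carbon, which carries an aryl group substituted at both ortho positions, and the exo preference may erode in favour of the endo approach. The fallback sets out from 11, 15 and 19 and comes back at 23; it exchanges the roles of the two halves so that the hindered flavone sits on the diene, a pairing with close precedent for this family of adducts. Aldol condensation of 15 with 19 under the conditions of step 11 would give the chalcone (E)-1-[2-hydroxy-3-prenyl-4-(TBSO)phenyl]-3-[2,4-bis(TBSO)phenyl]prop-2-en-1-one F1. Suzuki–Miyaura coupling of iodide 11 with (E)-2-(3-methylbuta-1,3-dien-1-yl)-4,4,5,5-tetramethyl-1,3,2-dioxaborolane (Pd(PPh3)4, CsF, dioxane, 70 °C) would give the diene 8-[(1E)-3-methylbuta-1,3-dien-1-yl]-3-prenyl-2-[2-(TBSO)-4-(prenyloxy)phenyl]-5,7-bis(TBSO)-4H-chromen-4-one F2. The VANOL borate-catalysed Diels–Alder reaction of F1 with F2, with separation of the exo adduct, would give the hexasilyl ether of the target F3, and Bu4NF as in step 16 would lead to 23.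

Step 16. Protonation may take place at the boron-bearing carbon instead of the remote alkene carbon, which would leave the alkene at C1''=C6'', and the freed polyphenol may oxidise or degrade in basic fluoride. The fallback sets out from 22 and comes back at 23. Oxidation of the carbon–boron bond with anhydrous Me3NO (THF, 60 °C) should give, with retention, the allylic alcohol 8-[(1S,2R,5R,6S)-2-hydroxy-5-[2,4-bis(TBSO)phenyl]-6-[2-hydroxy-3-prenyl-4-(TBSO)benzoyl]-3-methylcyclohex-3-en-1-yl]-3-prenyl-2-[2-(TBSO)-4-(prenyloxy)phenyl]-5,7-bis(TBSO)-4H-chromen-4-one F4. Mitsunobu displacement with 2-nitrobenzenesulfonyl hydrazide (PPh3, diethyl azodicarboxylate, −30 °C → rt) would give an allylic diazene that loses N2 with delivery of hydrogen to C6'' (reductive 1,3-transposition), which leads to the hexasilyl ether F3 already described. Removal of the silyl groups with Bu4NF as in step 16, now without a boron group in the molecule, would give 23.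

Step 14. Conjugate addition to the enone or enolisation of the methyl ketone may compete with 1,2-addition of the lithiated diborylmethane, and the elimination may not be fully E-selective. The fallback sets out from 20 and comes back at 21. Enol phosphate formation and elimination (LiN(iPr)2; ClP(O)(OEt)2; LiN(iPr)2, THF, −78 °C → rt) would convert the methyl ketone into the enyne (E)-1-[2,4-bis(TBSO)phenyl]but-1-en-3-yne F5. Zirconium-catalysed methylalumination (Me3Al, Cp2ZrCl2, CH2Cl2) followed by I2 would give, by syn addition, the dienyl iodide (1E,3E)-1-iodo-2-methyl-4-[2,4-bis(TBSO)phenyl]buta-1,3-diene F6. Miyaura borylation (B2pin2, PdCl2(dppf), KOPh, toluene, 50 °C) would then give 21 with retention of the alkene geometry.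

Further compounds
F1 | step 15 | (E)-1-[2-hydroxy-3-prenyl-4-(TBSO)phenyl]-3-[2,4-bis(TBSO)phenyl]prop-2-en-1-one | CC(C)=CCc1c(O[Si](C)(C)C(C)(C)C)ccc(C(=O)/C=C/c2ccc(O[Si](C)(C)C(C)(C)C)cc2O[Si](C)(C)C(C)(C)C)c1O
F2 | step 15 | 8-[(1E)-3-methylbuta-1,3-dien-1-yl]-3-prenyl-2-[2-(TBSO)-4-(prenyloxy)phenyl]-5,7-bis(TBSO)-4H-chromen-4-one | CC(=C)/C=C/c1c(O[Si](C)(C)C(C)(C)C)cc(O[Si](C)(C)C(C)(C)C)c2c(=O)c(CC=C(C)C)c(-c3ccc(OCC=C(C)C)cc3O[Si](C)(C)C(C)(C)C)oc12
F3 | step 15 | 8-[(1S,5R,6S)-5-[2,4-bis(TBSO)phenyl]-6-[2-hydroxy-3-prenyl-4-(TBSO)benzoyl]-3-methylcyclohex-2-en-1-yl]-3-prenyl-2-[2-(TBSO)-4-(prenyloxy)phenyl]-5,7-bis(TBSO)-4H-chromen-4-one | CC(C)=CCOc1ccc(-c2oc3c([C@H]4C=C(C)C[C@@H](c5ccc(O[Si](C)(C)C(C)(C)C)cc5O[Si](C)(C)C(C)(C)C)[C@@H]4C(=O)c4ccc(O[Si](C)(C)C(C)(C)C)c(CC=C(C)C)c4O)c(O[Si](C)(C)C(C)(C)C)cc(O[Si](C)(C)C(C)(C)C)c3c(=O)c2CC=C(C)C)c(O[Si](C)(C)C(C)(C)C)c1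
F4 | step 16 | 8-[(1S,2R,5R,6S)-2-hydroxy-5-[2,4-bis(TBSO)phenyl]-6-[2-hydroxy-3-prenyl-4-(TBSO)benzoyl]-3-methylcyclohex-3-en-1-yl]-3-prenyl-2-[2-(TBSO)-4-(prenyloxy)phenyl]-5,7-bis(TBSO)-4H-chromen-4-one | CC(C)=CCOc1ccc(-c2oc3c([C@H]4[C@@H](O)C(C)=C[C@@H](c5ccc(O[Si](C)(C)C(C)(C)C)cc5O[Si](C)(C)C(C)(C)C)[C@@H]4C(=O)c4ccc(O[Si](C)(C)C(C)(C)C)c(CC=C(C)C)c4O)c(O[Si](C)(C)C(C)(C)C)cc(O[Si](C)(C)C(C)(C)C)c3c(=O)c2CC=C(C)C)c(O[Si](C)(C)C(C)(C)C)c1
F5 | step 14 | (E)-1-[2,4-bis(TBSO)phenyl]but-1-en-3-yne | C#C/C=C/c1ccc(O[Si](C)(C)C(C)(C)C)cc1O[Si](C)(C)C(C)(C)C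
F6 | step 14 | (1E,3E)-1-iodo-2-methyl-4-[2,4-bis(TBSO)phenyl]buta-1,3-diene | CC(/C=C/c1ccc(O[Si](C)(C)C(C)(C)C)cc1O[Si](C)(C)C(C)(C)C)=C\I
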